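- elm: D 0.31 M; J 66 mM (held); the very flask that is asked about, followed so far
- flask: D 0.31 M; J 66 mM (held); time 3.0 min

elm run (percent of the D charged)

| time / s | L / % | D / % |
|---|---|---|
| 10.0 | 3.6 | 93.0 |
| 15.0 | 5.3 | 88.0 |
| 30.0 | 9.3 | 75.6 |

(scatter of a reading: 0.5 percentage points)

- at the start none of J is in solution

- Monday's: doubling the transfer coefficient of J, all else as stated
- Tuesday's: doubling the saturation concentration of J, all else as stated

- the L standing at 3.0 min, as a percentage of the D charged
- the change that raises the amount of L at 3.0 min, in percent of the D charged most ("none" if none brings more than 2 percentage points) (Monday's / Tuesday's / none)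
- amount of L at 3.0 min, in percent of the D charged, after Tuesday's

**Fraction left.** At late times this flask is best read from what remains, so I worked with the fraction of D left and took k, the pseudo-first-order decay constant of D with J held, as the logarithm of that fraction's fall per unit time between the first and last readings: 0.0104 s⁻¹. Carried on from the last reading to 3.0 min, k left 16.0% of D.

**Share of L.** Of the D gone by 30.0 s, L made up a share s of 38.1%, and with s held fixed I had 32.0% of L at 3.0 min.

**Weak link.** That fixed s was the weak link, since s had read 44.2% at 15.0 s, a fall of 0.00982 s⁻¹, and this rate run on gave 7.34%. But the last s predicts 4.57% of L at 15.0 s where 5.3% was read, a gap to hold against a scatter of 0.5 percentage points, so I used half that rate and committed to 15.3%. For Tuesday's I doubled both rates, which squares the fraction of D left, and got 8.51%, a loss.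

**The forecast.** The forecast gave 7.5%, 3% after Tuesday's and none as the best change, reasoning “so J sits near saturation”; I reckoned no figure for Monday's, and my figure for L stood higher.

**The flask.** The flask gave 15.9% at 3.0 min, 7.58% after Tuesday's and none as the best change, by these steps:

    L ⇌ E (K = 1.60, k = 0.260 s⁻¹)
    D + Q → L (k = 0.230 M⁻¹ s⁻¹)
    Q + L → G (k = 0.350 M⁻¹ s⁻¹)
    2 Q → X (k = 0.260 M⁻¹ s⁻¹)
    J ⇌ Q, rate k5*(csat - [Q]) (kL = 0.210 s⁻¹)

In this flask L had stood at 17.2% at 1.50 min. Against k's 16.0%, this flask held 14% of D at 3.0 min. In the neighbouring flask read at 80 s, k gave 45.0% of D, and that flask held 43.7%.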